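**Retrosynthetic overview**

1. The last step closes the spiro-tetrahydrofuran: acid-triggered trans-diaxial addition of H (to C8) and of the C13 oxygen (to C9) across a Δ8(9) alkene of a trans-decalin sets C8 and C9 together. The side chain C11–C16 (lactone preformed, C13 from (R)-malic acid) is joined to C9 by Negishi coupling of a ring-B enol triflate.
2. Ring B is closed at C7–C8 by gold-catalysed 6-endo-dig carbocyclization of a C9 silyl enol ether onto an ethynyl group on C5. The enabling feature: C9 (the spiro-ether carbon, flanked by quaternary C10) can be carried as a ketone whose only enolizable position is C8, while C7 is the terminal carbon of an alkyne held trans-diequatorial to the C10 acyl group on ring A.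
3. Ring A comes from an enantioselective Diels–Alder reaction of an (E)-enynal with a 2-silyloxydiene (sets C5/C10); C4 is set by benzyloxymethylation, C3 by hydroxyl-directed reduction.
4. Order of ring formation: ring A (cycloaddition), ring B (key step), spiro-tetrahydrofuran (last step); the lactone ring is brought in intact.

Key step: step 9

Remark 1: labdane numbering (C1–C20) is used for all intermediates; α/β refer to the usual drawing in which the C10 methyl is β.
Remark 2 (assumption): the (R)-configured oxazaborolidinium catalyst in step 3 is taken to give the (1S,6S) adduct 6 by the usual formyl C–H···O binding model; if the sense of induction is the opposite, the mirror-image catalyst is used and nothing else changes.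

**Route**

Step 1
Reactants: 1 3-(trimethylsilyl)prop-2-ynal; 2 2-(triphenyl-λ5-phosphanylidene)propanal
Product: 3 (E)-2-methyl-5-(trimethylsilyl)pent-2-en-4-ynal
Conditions: CH2Cl2, 0 °C → rt
Reagents that add atoms: none
Why: Wittig olefination of a reactive ynal with a stabilized formyl ylide should give the (E)-enal (alkynyl trans to CHO), the geometry that later places the alkyne cis to the C10 methyl.

Step 2
Reactants: 4 pent-1-en-3-one
Product: 5 (Z)-tert-butyldimethyl(penta-1,3-dien-3-yloxy)silane
Conditions: TBSOTf, Et3N, Et2O, 0 °C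
Reagents that add atoms: tert-butyldimethylsilyl trifluoromethanesulfonate, CC(C)(C)[Si](C)(C)OS(=O)(=O)C(F)(F)F
Why: soft enolization of the ethyl ketone should give the (Z)-2-silyloxy-1,3-diene, whose methyl group sits on the outside of the s-cis diene.

Step 3
Reactants: 3 (E)-2-methyl-5-(trimethylsilyl)pent-2-en-4-ynal; 5 (Z)-tert-butyldimethyl(penta-1,3-dien-3-yloxy)silane
Product: 6 (1S,6S)-4-(tert-butyldimethylsilyloxy)-1,5-dimethyl-6-[(trimethylsilyl)ethynyl]cyclohex-3-ene-1-carbaldehyde (epimers at the ring CHCH3 carbon)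
Conditions: (R)-B-(o-tolyl)-diphenylprolinol oxazaborolidine·HNTf2 (20 mol %), CH2Cl2, −78 → −40 °C
Reagents that add atoms: none
Why: catalytic enantioselective Diels–Alder reaction of an α-substituted enal under a chiral oxazaborolidinium Lewis acid; the enol-ether terminus (C4) bonds to the β-carbon (C5), suprafacial addition to the (E)-enal fixes alkynyl cis to the C10 methyl and trans to CHO, the catalyst fixes the absolute sense, and the endo/exo-dependent C4 centre is erased later.

Step 4
Reactants: 6 (1S,6S)-4-(tert-butyldimethylsilyloxy)-1,5-dimethyl-6-[(trimethylsilyl)ethynyl]cyclohex-3-ene-1-carbaldehyde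
Product: 7 1-[(1S,6S)-4-(tert-butyldimethylsilyloxy)-1,5-dimethyl-6-[(trimethylsilyl)ethynyl]cyclohex-3-en-1-yl]propan-1-ol (carbinol epimers)
Conditions: EtMgBr, THF, −78 → 0 °C
Reagents that add atoms: ethylmagnesium bromide, CC[Mg]Br
Why: Grignard addition to the non-enolizable neopentyl aldehyde brings in C8 and C17; the carbinol epimers are inconsequential because C9 is oxidized in step 8.

Step 5
Reactants: 7 1-[(1S,6S)-4-(tert-butyldimethylsilyloxy)-1,5-dimethyl-6-[(trimethylsilyl)ethynyl]cyclohex-3-en-1-yl]propan-1-ol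
Product: 10 4-(1-hydroxypropyl)-4,6-dimethyl-5-[(trimethylsilyl)ethynyl]cyclohex-2-en-1-one (alkynyl cis to the 4-methyl), via α-phenylselanyl ketone 8 (not isolated), via selenoxide 9 (not isolated)
Conditions: PhSeCl, CH2Cl2, −78 °C; then H2O2, pyridine, 0 °C → rt
Reagents that add atoms: none
Why: selenylation of the silyl enol ether at C2 followed by selenoxide syn-elimination toward C1 should give the C1=C2 enone regiospecifically, which blocks C2 so that only C4 can be enolized in the next step.

Step 6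
Reactants: 10 4-(1-hydroxypropyl)-4,6-dimethyl-5-[(trimethylsilyl)ethynyl]cyclohex-2-en-1-one
Product: 12 6-(benzyloxymethyl)-4,6-dimethyl-4-[1-(triethylsilyloxy)propyl]-5-[(trimethylsilyl)ethynyl]cyclohex-2-en-1-one (CH2OBn trans to the alkynyl group), via bis(triethylsilyl) dienol ether 11 (not isolated)
Conditions: TESOTf, Et3N, CH2Cl2, 0 °C; then BnOCH2Cl, ZnBr2 (20 mol %), CH2Cl2, −40 → 0 °C
Reagents that add atoms: triethylsilyl trifluoromethanesulfonate, CC[Si](CC)(CC)OS(=O)(=O)C(F)(F)F; benzyl chloromethyl ether, ClCOCc1ccccc1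
Why: Mukaiyama-type alkylation of the cross-conjugated silyl dienol ether (γ-position C10 is quaternary, so only C4 is nucleophilic) should create the C4 quaternary centre, the electrophile entering on the α face anti to the pseudoaxial C10 methyl and the C5 alkynyl group (CH2OBn α, CH3 β).

Step 7
Reactants: 12 6-(benzyloxymethyl)-4,6-dimethyl-4-[1-(triethylsilyloxy)propyl]-5-[(trimethylsilyl)ethynyl]cyclohex-2-en-1-one
Product: 13 6-(benzyloxymethyl)-5-ethynyl-4-(1-hydroxypropyl)-4,6-dimethylcyclohex-2-en-1-one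
Conditions: Bu4NF, AcOH, THF, 0 °C → rt
Reagents that add atoms: none
Why: buffered fluoride cleaves the secondary triethylsilyl ether and the C(sp)–Si bond in one operation; C4 carries no hydrogen, so the β-benzyloxy ketone cannot eliminate.

Step 8
Reactants: 13 6-(benzyloxymethyl)-5-ethynyl-4-(1-hydroxypropyl)-4,6-dimethylcyclohex-2-en-1-one
Product: 14 6-(benzyloxymethyl)-5-ethynyl-4,6-dimethyl-4-propanoylcyclohex-2-en-1-one
Conditions: Dess–Martin periodinane, CH2Cl2, rt
Reagents that add atoms: none
Why: Dess–Martin oxidation of the secondary alcohol gives the C9 ethyl ketone, now the only enolizable carbonyl group in the molecule (enolizable only at C8).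

Step 9
Reactants: 14 6-(benzyloxymethyl)-5-ethynyl-4,6-dimethyl-4-propanoylcyclohex-2-en-1-one
Product: 16 trans-fused 5-(benzyloxymethyl)-2,5,8a-trimethyl-4a,5-dihydronaphthalene-1,6(2H,8aH)-dione (C8 epimers), via tert-butyldimethylsilyl enol ether 15 (not isolated)
Conditions: TBSOTf, Et3N, CH2Cl2, 0 °C; then (t-Bu)2(2-biphenylyl)PAuNTf2 (5 mol %), CH2Cl2/MeOH 10:1, rt
Reagents that add atoms: none
Why: Soft enolization can only give the C9 silyl enol ether 15, because C10 is quaternary and the ring-A enone has no enolizable hydrogen; the cationic monovalent gold complex then π-activates the terminal alkyne, C8 attacks the terminal carbon C7 anti to gold, methanol removes the silyl group and protodeauration releases the β,γ-unsaturated ketone (closest precedent: gold-catalysed Conia-ene-type carbocyclization of silyl enol ethers onto alkynes). Ring B is closed in the 6-endo-dig mode and is trans-fused because the ethynyl and acyl groups are trans-diequatorial on ring A. The only new stereocentre, C8, lies α to the C9 ketone and may form as a mixture; this is inconsequential because C8 becomes sp2 again in step 13 and is set for good in step 21. The selectivity needed is 6-endo attack at C7 against 5-exo attack at the internal alkyne carbon; the bulky biarylphosphine ligand and the strain of the alternative trans-fused methylenecyclopentanone should favour C7. Chemoselectivity rests on the substrate: the benzyl ether oxygen is far less nucleophilic than the enol ether and the electron-poor enone alkene is inert to the π-acid.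

Step 10
Reactants: 16 trans-fused 5-(benzyloxymethyl)-2,5,8a-trimethyl-4a,5-dihydronaphthalene-1,6(2H,8aH)-dione
Product: 17 trans-fused 5-(hydroxymethyl)-2,5,8a-trimethyldecahydronaphthalene-1,6-dione (C8 epimers)
Conditions: H2 (1 atm), Pd/C, EtOAc/EtOH, rt
Reagents that add atoms: none
Why: one hydrogenation saturates C6=C7 and C1=C2 and cleaves the benzyl ether; if palladium moves C6=C7 to C5=C6, addition from the α face (anti to the axial C4 and C10 methyls) should give the same trans-fused product.

Step 11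
Reactants: 17 trans-fused 5-(hydroxymethyl)-2,5,8a-trimethyldecahydronaphthalene-1,6-dione
Product: 18 trans-fused 6β-hydroxy-5-(hydroxymethyl)-2,5,8a-trimethyloctahydronaphthalen-1(2H)-one (labdane 3β,18-diol 9-ketone)
Conditions: Me4NBH(OAc)3, AcOH/MeCN, −20 °C
Reagents that add atoms: none
Why: hydroxyl-directed (Evans–Saksena type) reduction; the C18 hydroxyl binds boron and delivers hydride to C3 from the α face (3β-OH), while the hindered, undirected C9 ketone is left.

Step 12
Reactants: 18 trans-fused 6β-hydroxy-5-(hydroxymethyl)-2,5,8a-trimethyloctahydronaphthalen-1(2H)-one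
Product: 19 3β,18-O-isopropylidene acetal of 18
Conditions: Me2C(OMe)2, pyridinium p-toluenesulfonate (cat.), CH2Cl2, rt
Reagents that add atoms: 2,2-dimethoxypropane, COC(C)(C)OC
Why: the 1,3-diol forms a six-membered acetonide, leaving C8–H next to the C9 ketone as the only acidic site.

Step 13
Reactants: 19 3β,18-O-isopropylidene acetal of 18
Product: 21 Δ8(9) enol trifluoromethanesulfonate of 19, via potassium enolate 20 (not isolated)
Conditions: KN(SiMe3)2, THF, −78 → 0 °C; then PhNTf2, −78 °C → rt
Reagents that add atoms: N-phenylbis(trifluoromethanesulfonimide), O=S(=O)(N(c1ccccc1)S(=O)(=O)C(F)(F)F)C(F)(F)F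
Why: only C8 can be deprotonated (C10 is quaternary), so O-triflation gives a single tetrasubstituted enol triflate and erases the C8 centre.

Step 14
Reactants: 22 (R)-malic acid
Product: 23 2-[(2R,4R)-2-tert-butyl-5-oxo-1,3-dioxolan-4-yl]acetic acid
Conditions: pivalaldehyde, TsOH (cat.), H2SO4 (cat.), pentane, reflux, water separator
Reagents that add atoms: pivalaldehyde, CC(C)(C)C=O
Why: the α-hydroxy acid part condenses to the cis-2-tert-butyl-1,3-dioxolan-4-one, which stores the C13 configuration in the acetal centre.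

Step 15
Reactants: 23 2-[(2R,4R)-2-tert-butyl-5-oxo-1,3-dioxolan-4-yl]acetic acid
Product: 25 2-[(2R,4R)-2-tert-butyl-5-oxo-4-(prop-2-en-1-yl)-1,3-dioxolan-4-yl]acetic acid, via dilithium enolate carboxylate 24 (not isolated)
Conditions: LiN(SiMe3)2 (2.2 equiv), THF, −78 °C; allyl bromide, −78 → −20 °C
Reagents that add atoms: allyl bromide, C=CCBr
Why: alkylation of the dioxolanone enolate anti to the tert-butyl group (self-regeneration of the stereocentre, net retention) makes C13 quaternary with defined configuration.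

Step 16
Reactants: 25 2-[(2R,4R)-2-tert-butyl-5-oxo-4-(prop-2-en-1-yl)-1,3-dioxolan-4-yl]acetic acid
Product: 27 (R)-4-hydroxy-4-(prop-2-en-1-yl)oxolan-2-one, via sodium dihydroxy carboxylate 26 (not isolated)
Conditions: NaBH4, EtOH, 0 °C → rt; then 2 M HCl, rt
Reagents that add atoms: none
Why: borohydride reduces only the activated acylal carbonyl (the carboxylate is inert) to the C16 carbinol with loss of the pivalaldehyde unit, and acid closes the γ-lactone; no bond to C13 is broken.

Step 17
Reactants: 27 (R)-4-hydroxy-4-(prop-2-en-1-yl)oxolan-2-one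
Product: 28 (R)-4-(prop-2-en-1-yl)-4-(triethylsilyloxy)oxolan-2-one
Conditions: TESOTf, 2,6-lutidine, CH2Cl2, −78 → 0 °C
Reagents that add atoms: triethylsilyl trifluoromethanesulfonate, CC[Si](CC)(CC)OS(=O)(=O)C(F)(F)F
Why: silyl triflate silylation protects the tertiary β-hydroxy lactone against elimination and against protonolysis of the later organozinc reagent.

Step 18
Reactants: 28 (R)-4-(prop-2-en-1-yl)-4-(triethylsilyloxy)oxolan-2-one
Product: 30 (R)-4-(2-hydroxyethyl)-4-(triethylsilyloxy)oxolan-2-one, via ozonide 29 (not isolated)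
Conditions: O3, CH2Cl2, −78 °C; then NaBH4, MeOH, −78 → 0 °C
Reagents that add atoms: ozone, [O-][O+]=O
Why: ozonolysis with reductive work-up trims the allyl group to the two-carbon arm C12–C11 ending in a primary alcohol; the lactone survives borohydride at low temperature.

Step 19
Reactants: 30 (R)-4-(2-hydroxyethyl)-4-(triethylsilyloxy)oxolan-2-one
Product: 31 (S)-4-(2-iodoethyl)-4-(triethylsilyloxy)oxolan-2-one
Conditions: I2, PPh3, imidazole, CH2Cl2, 0 °C
Reagents that add atoms: iodine, II
Why: Appel-type iodination of the primary alcohol under neutral conditions (the descriptor changes by priority only).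

Step 20
Reactants: 31 (S)-4-(2-iodoethyl)-4-(triethylsilyloxy)oxolan-2-one; 21 Δ8(9) enol trifluoromethanesulfonate of 19
Product: 33 (13R)-3β,18-O-isopropylidene-13-(triethylsilyloxy)labd-8-en-15,16-olide, via alkylzinc iodide 32 (not isolated)
Conditions: Zn dust, LiCl, THF, 40 °C; then 21, Pd(OAc)2 (5 mol %), SPhos (10 mol %), THF/NMP, 50 °C
Reagents that add atoms: none
Why: Negishi coupling of a primary alkylzinc iodide (zinc insertion tolerates lactone and silyl ether) with the hindered cyclohexenyl triflate joins C11 to C9 without touching any stereocentre.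

Step 21
Reactants: 33 (13R)-3β,18-O-isopropylidene-13-(triethylsilyloxy)labd-8-en-15,16-olide
Product: 35 (3S,4R,5S,8R,9R,10S,13R)-3β,18-dihydroxy-9α,13-epoxylabdan-15,16-olide, via spiro ether acetonide 34 (not isolated)
Conditions: Tf2NH (20 mol %), CH2Cl2, −20 → 0 °C; then MeOH/H2O, 40 °C
Reagents that add atoms: none
Why: Brønsted-acid hydroalkoxylation of the tetrasubstituted alkene in the 5-exo mode, in which the proton adds to C8 from the β face and the C13 oxygen (silyl group lost to triflimide) attacks C9 from the α face (trans-diaxial addition), should give 8β-H/8α-CH3 and the 9α-oxygen, whereas attack at C8 would need an axial C–O bond syn to the C10 methyl; C13 keeps its configuration because its C–O bond is never broken, and aqueous methanol then removes the acetonide.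

**Compound list**

1 | 3-(trimethylsilyl)prop-2-ynal | C[Si](C)(C)C#CC=O | starting material
2 | 2-(triphenyl-λ5-phosphanylidene)propanal | CC(C=O)=P(c1ccccc1)(c1ccccc1)c1ccccc1 | starting material
3 | (E)-2-methyl-5-(trimethylsilyl)pent-2-en-4-ynal | C[Si](C)(C)C#C/C=C(\C)C=O | intermediate
4 | pent-1-en-3-one | C=CC(=O)CC | starting material
5 | (Z)-tert-butyldimethyl(penta-1,3-dien-3-yloxy)silane | C=C/C(O[Si](C)(C)C(C)(C)C)=C/C | intermediate
6 | (1S,6S)-4-(tert-butyldimethylsilyloxy)-1,5-dimethyl-6-[(trimethylsilyl)ethynyl]cyclohex-3-ene-1-carbaldehyde; alkynyl cis to the 1-methyl, ring CHCH3 carbon epimeric | C[Si](C)(C)C#C[C@H]1C(C)C(O[Si](C)(C)C(C)(C)C)=CC[C@]1(C)C=O | intermediate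
7 | 1-[(1S,6S)-4-(tert-butyldimethylsilyloxy)-1,5-dimethyl-6-[(trimethylsilyl)ethynyl]cyclohex-3-en-1-yl]propan-1-ol; carbinol epimers | C[Si](C)(C)C#C[C@H]1C(C)C(O[Si](C)(C)C(C)(C)C)=CC[C@]1(C)C(O)CC | intermediate
8 | 4-(1-hydroxypropyl)-2,4-dimethyl-6-(phenylselanyl)-3-[(trimethylsilyl)ethynyl]cyclohexan-1-one; alkynyl cis to the 4-methyl | C[Si](C)(C)C#C[C@H]1C(C)C(=O)C([Se]c2ccccc2)C[C@]1(C)C(O)CC | intermediate
9 | selenoxide of 8 | C[Si](C)(C)C#C[C@H]1C(C)C(=O)C([Se](=O)c2ccccc2)C[C@]1(C)C(O)CC | intermediate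
10 | 4-(1-hydroxypropyl)-4,6-dimethyl-5-[(trimethylsilyl)ethynyl]cyclohex-2-en-1-one; alkynyl cis to the 4-methyl, epimers at C6 and at the carbinol | C[Si](C)(C)C#C[C@H]1C(C)C(=O)C=C[C@]1(C)C(O)CC | intermediate
11 | bis(triethylsilyl) derivative of 10: cross-conjugated triethylsilyl dienol ether of the ring ketone plus triethylsilyl ether of the carbinol | C[Si](C)(C)C#C[C@H]1C(C)=C(O[Si](CC)(CC)CC)C=C[C@]1(C)C(O[Si](CC)(CC)CC)CC | intermediate
12 | 6-(benzyloxymethyl)-4,6-dimethyl-4-[1-(triethylsilyloxy)propyl]-5-[(trimethylsilyl)ethynyl]cyclohex-2-en-1-one; CH2OBn trans to the alkynyl group, alkynyl cis to both methyls (labdane 4α-CH2OBn, 5β-alkynyl, 10β-CH3) | C[Si](C)(C)C#C[C@H]1[C@](C)(COCc2ccccc2)C(=O)C=C[C@]1(C)C(O[Si](CC)(CC)CC)CC | intermediate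
13 | 6-(benzyloxymethyl)-5-ethynyl-4-(1-hydroxypropyl)-4,6-dimethylcyclohex-2-en-1-one; ring stereochemistry as in 12 | C#C[C@H]1[C@](C)(COCc2ccccc2)C(=O)C=C[C@]1(C)C(O)CC | intermediate
14 | 6-(benzyloxymethyl)-5-ethynyl-4,6-dimethyl-4-propanoylcyclohex-2-en-1-one; ring stereochemistry as in 12 | C#C[C@H]1[C@](C)(COCc2ccccc2)C(=O)C=C[C@]1(C)C(=O)CC | intermediate
15 | tert-butyldimethylsilyl enol ether of the propanoyl group of 14 | C#C[C@H]1[C@](C)(COCc2ccccc2)C(=O)C=C[C@]1(C)C(O[Si](C)(C)C(C)(C)C)=CC | intermediate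
16 | trans-fused 5-(benzyloxymethyl)-2,5,8a-trimethyl-4a,5-dihydronaphthalene-1,6(2H,8aH)-dione; 4a-H α, 8a-CH3 β, 5-CH3 β, 5-CH2OBn α, C2 epimers (labdane 1,6-dien-3,9-dione) | CC1C=C[C@H]2[C@](C)(COCc3ccccc3)C(=O)C=C[C@]2(C)C1=O | intermediate
17 | trans-fused 5-(hydroxymethyl)-2,5,8a-trimethyldecahydronaphthalene-1,6-dione; stereochemistry as in 16, C2 epimers | CC1CC[C@H]2[C@](C)(CO)C(=O)CC[C@]2(C)C1=O | intermediate
18 | trans-fused 6β-hydroxy-5α-(hydroxymethyl)-2,5β,8aβ-trimethyloctahydronaphthalen-1(2H)-one; C2 epimers | CC1CC[C@H]2[C@](C)(CO)[C@@H](O)CC[C@]2(C)C1=O | intermediate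
19 | 3β,18-O-isopropylidene acetal of 18 | CC1CC[C@H]2[C@]3(C)COC(C)(C)O[C@H]3CC[C@]2(C)C1=O | intermediate
20 | potassium Δ8(9) enolate of 19 | CC=1CC[C@H]2[C@]3(C)COC(C)(C)O[C@H]3CC[C@]2(C)C=1O[K] | intermediate
21 | Δ8(9) enol trifluoromethanesulfonate of 19 | CC=1CC[C@H]2[C@]3(C)COC(C)(C)O[C@H]3CC[C@]2(C)C=1OS(=O)(=O)C(F)(F)F | intermediate
22 | (R)-malic acid | O[C@H](CC(=O)O)C(=O)O | starting material
23 | 2-[(2R,4R)-2-tert-butyl-5-oxo-1,3-dioxolan-4-yl]acetic acid | OC(=O)C[C@H]1O[C@@H](C(C)(C)C)OC1=O | intermediate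
24 | dilithium salt of 23 (lithium carboxylate, lithium dioxolanone enolate) | [Li]OC(=O)CC1=C(O[Li])O[C@H](C(C)(C)C)O1 | intermediate
25 | 2-[(2R,4R)-2-tert-butyl-5-oxo-4-(prop-2-en-1-yl)-1,3-dioxolan-4-yl]acetic acid | OC(=O)C[C@@]1(CC=C)O[C@@H](C(C)(C)C)OC1=O | intermediate
26 | sodium (R)-3-hydroxy-3-(hydroxymethyl)hex-5-enoate | C=CC[C@@](CC(=O)[O-])(CO)O.[Na+] | intermediate
27 | (R)-4-hydroxy-4-(prop-2-en-1-yl)oxolan-2-one | C=CC[C@@]1(COC(=O)C1)O | intermediate
28 | (R)-4-(prop-2-en-1-yl)-4-(triethylsilyloxy)oxolan-2-one | C=CC[C@@]1(COC(=O)C1)O[Si](CC)(CC)CC | intermediate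
29 | ozonide (1,2,4-trioxolane) of 28 | C1(C[C@@]2(COC(=O)C2)O[Si](CC)(CC)CC)OOCO1 | intermediate
30 | (R)-4-(2-hydroxyethyl)-4-(triethylsilyloxy)oxolan-2-one | OCC[C@@]1(COC(=O)C1)O[Si](CC)(CC)CC | intermediate
31 | (S)-4-(2-iodoethyl)-4-(triethylsilyloxy)oxolan-2-one | ICC[C@@]1(COC(=O)C1)O[Si](CC)(CC)CC | intermediate
32 | alkylzinc iodide from 31 | I[Zn]CC[C@@]1(COC(=O)C1)O[Si](CC)(CC)CC | intermediate
33 | (13R)-3β,18-O-isopropylidene-13-(triethylsilyloxy)labd-8-en-15,16-olide | CC=1CC[C@H]2[C@]3(C)COC(C)(C)O[C@H]3CC[C@]2(C)C=1CC[C@@]4(COC(=O)C4)O[Si](CC)(CC)CC | intermediate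
34 | 3β,18-O-isopropylidene acetal of the target | C[C@@H]1CC[C@H]2[C@]3(C)COC(C)(C)O[C@H]3CC[C@]2(C)[C@@]14CC[C@@]5(COC(=O)C5)O4 | intermediate
35 | (3S,4R,5S,8R,9R,10S,13R)-3β,18-dihydroxy-9α,13-epoxylabdan-15,16-olide | C[C@@H]1CC[C@H]2[C@](C)(CO)[C@@H](O)CC[C@]2(C)[C@@]12CC[C@@]1(COC(=O)C1)O2 | target

**Step count and risks**

Total step count: 21. Longest linear sequence: 14 steps (steps 1, 3 to 13, 20, 21).

Steps most likely to fail:

Step 9 (key step). The enol ether may attack the internal alkyne carbon (5-exo-dig closure), or the alkyne or enol ether may be hydrolysed before cyclization. The fallback sets out from 14 and closes the same C7–C8 bond by an aldol condensation. Anti-Markovnikov hydration of the terminal alkyne (RuCpCl(dppm), i-PrOH/H2O, 100 °C) would give the aldehyde 2-[2-(benzyloxymethyl)-2,4-dimethyl-3-oxo-6-propanoylcyclohex-4-en-1-yl]acetaldehyde F1. Acid-catalysed intramolecular aldol condensation of the C8 enol onto the C7 aldehyde (TsOH, benzene, 60 °C) would give the ring-B enone 5-(benzyloxymethyl)-2,5,8a-trimethyl-4a,5-dihydronaphthalene-1,6(4H,8aH)-dione F2 (C7=C8). Hydrogenation under the conditions of step 10 returns to the route at 17.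

Step 21. The C9 cation may suffer methyl migration from C10, the hydroxyl may attack C8 instead of C9, or the proton may be delivered to the wrong face of C8. The fallback sets out from 33 and replaces the cationic addition by a conjugate addition. Allylic oxidation at C7 (CrO3, 3,5-dimethylpyrazole, CH2Cl2, −20 °C) would give the 8-en-7-one (13R)-3β,18-O-isopropylidene-7-oxo-13-(triethylsilyloxy)labd-8-en-15,16-olide F3. Fluoride (Bu4NF, THF, 0 °C) would remove the silyl group, and the tertiary alkoxide would add to C9 in a 5-exo oxa-Michael reaction (axial attack, C8 equilibrated next to the ketone) to give the 7-oxo spiro ether 3β,18-O-isopropylidene-7-oxo-9α,13-epoxylabdan-15,16-olide F4. Ethane-1,2-dithiol with BF3·OEt2 would give the 7,7-ethylenedithio derivative of the target F5, with loss of the acetonide. Raney nickel in ethanol then comes back to the route at the target 35.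

Step 3. The trisubstituted enal may turn over slowly, Mukaiyama aldol addition of the silyloxydiene to the aldehyde may compete, or facial selectivity may be poor. The fallback sets out from 3 and 5 and resolves a racemate. Me2AlCl in CH2Cl2 at −78 °C would give racemic 6, that is 6 together with its mirror image, (1R,6R)-4-(tert-butyldimethylsilyloxy)-1,5-dimethyl-6-[(trimethylsilyl)ethynyl]cyclohex-3-ene-1-carbaldehyde F6. NaBH4 reduction would give the primary alcohol [(1S,6S)-4-(tert-butyldimethylsilyloxy)-1,5-dimethyl-6-[(trimethylsilyl)ethynyl]cyclohex-3-en-1-yl]methanol F7 and its mirror image, the (1R,6R) alcohol F8. Lipase-catalysed acetylation (Burkholderia cepacia lipase, vinyl acetate) would convert one antipode into its acetate, written here for the unwanted one as the (1R,6R) acetate F9. The remaining alcohol F7 is separated and oxidized with Dess–Martin periodinane, which comes back to the route at 6.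

Further compounds
F1 | step 9 | 2-[2-(benzyloxymethyl)-2,4-dimethyl-3-oxo-6-propanoylcyclohex-4-en-1-yl]acetaldehyde (ring stereochemistry as in 14) | O=CC[C@H]1[C@](C)(COCc2ccccc2)C(=O)C=C[C@]1(C)C(=O)CC
F2 | step 9 | trans-fused 5-(benzyloxymethyl)-2,5,8a-trimethyl-4a,5-dihydronaphthalene-1,6(4H,8aH)-dione (labdane 1,7-dien-3,9-dione) | CC1=CC[C@H]2[C@](C)(COCc3ccccc3)C(=O)C=C[C@]2(C)C1=O
F3 | step 21 | (13R)-3β,18-O-isopropylidene-7-oxo-13-(triethylsilyloxy)labd-8-en-15,16-olide | CC=1C(=O)C[C@H]2[C@]3(C)COC(C)(C)O[C@H]3CC[C@]2(C)C=1CC[C@@]4(COC(=O)C4)O[Si](CC)(CC)CC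
F4 | step 21 | 3β,18-O-isopropylidene-7-oxo-9α,13-epoxylabdan-15,16-olide (8α-methyl, 13R) | C[C@@H]1C(=O)C[C@H]2[C@]3(C)COC(C)(C)O[C@H]3CC[C@]2(C)[C@@]14CC[C@@]5(COC(=O)C5)O4
F5 | step 21 | 7,7-(ethane-1,2-diyldisulfanediyl)-3β,18-dihydroxy-9α,13-epoxylabdan-15,16-olide | C[C@@H]1C2(SCCS2)C[C@H]3[C@](C)(CO)[C@@H](O)CC[C@]3(C)[C@@]14CC[C@@]5(COC(=O)C5)O4
F6 | step 3 | (1R,6R)-4-(tert-butyldimethylsilyloxy)-1,5-dimethyl-6-[(trimethylsilyl)ethynyl]cyclohex-3-ene-1-carbaldehyde | C[Si](C)(C)C#C[C@@H]1C(C)C(O[Si](C)(C)C(C)(C)C)=CC[C@@]1(C)C=O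
F7 | step 3 | [(1S,6S)-4-(tert-butyldimethylsilyloxy)-1,5-dimethyl-6-[(trimethylsilyl)ethynyl]cyclohex-3-en-1-yl]methanol | C[Si](C)(C)C#C[C@H]1C(C)C(O[Si](C)(C)C(C)(C)C)=CC[C@]1(C)CO
F8 | step 3 | [(1R,6R)-4-(tert-butyldimethylsilyloxy)-1,5-dimethyl-6-[(trimethylsilyl)ethynyl]cyclohex-3-en-1-yl]methanol | C[Si](C)(C)C#C[C@@H]1C(C)C(O[Si](C)(C)C(C)(C)C)=CC[C@@]1(C)CO
F9 | step 3 | [(1R,6R)-4-(tert-butyldimethylsilyloxy)-1,5-dimethyl-6-[(trimethylsilyl)ethynyl]cyclohex-3-en-1-yl]methyl acetate | C[Si](C)(C)C#C[C@@H]1C(C)C(O[Si](C)(C)C(C)(C)C)=CC[C@@]1(C)COC(C)=O
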